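**Stalled clock.** Time stopped paying in the teal flask near 6.00 h: its target read 69.9%, 70.7% and 70.0% up to 10.0 h. This teal flask is the one asked about.

| setting | teal | blue | flask |
|---|---|---|---|
| starting material | 12 mM | 8 mM | 12 mM |
| second substrate | 4 equiv | 4 equiv | 4.00 equiv |
| precatalyst | 0.0028 mol% | 0.0028 mol% | 0.0028 mol% |
| remark | the very flask that is asked about, followed so far | run made earlier |  |
| time |  |  | 15 h |

teal run (percent of the starting material charged): time / h: target / % = 1.33: 15.1; 2.50: 39.5; 4.00: 60.5; 5.00: 66.8; 6.00: 69.9; 8.00: 70.7; 10.0: 70.0

blue run (percent of the starting material charged): time / min: target / % = 6.00: 0; 20.0: 1.3; 40.0: 3.7; 50.0: 4.7; 80.0: 11.6; 90.0: 14.5; 120: 22.7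

(scatter of a reading: 0.3 percentage points)

- elm: at 15 h take out 90% of the target then present, then wait 15 h
- cedar: change nothing and wait 15 h more
- oak: at 15 h add precatalyst, 50.0% of the amount charged, then wait 15 h
- ash: at 15 h add second substrate, 50.0% of the amount charged, then wait 15 h

- what is taken out of target is counted as made
- additions bring no volume worth counting

1. target, in percent of the starting material first charged, at 15 h
2. which option adds most target ("none" when 2 percentage points or less is all one gets) (elm / cedar / oak / ash / none)
3. target present, with what was taken out counted in, in percent of the starting material first charged, after cedar
4. target present, with what was taken out counted in, in percent of the starting material first charged, after ash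

**Stop quotient.** I averaged those readings to a plateau of 70.2%. I took the stop for a balance and assumed that one first product leaves with each target. At a balance, forward rate divided by back rate is one, and catalyst amount and time cancel in that division. This leaves 0.501, the stop quotient: target times first product over starting material times second substrate, the equilibrium constant of the teal flask as read.

**Hand chain.** So I put the teal flask at 70.2% at 15 h, and cedar and oak leave the quotient where it stood. I reckoned ash, with 50.0% more second substrate, at 77.2%, a gain of 7 percentage points. Elm removes 90% of the target while first product stays, and the quotient then asks for 17 points more, more than ash brings. I committed to elm.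

**Weak link.** The chain hangs on the stop being a balance, and its sharpness argues against that. But the blue run's slope from 90.0 min to 120 min was 2.28 times its slope from 20.0 min to 40.0 min, with target still at 22.7%. Activity in the blue run was climbing there, so an early rate from that run understates its late one. I therefore kept the balance and did not read the sharp stop in the teal flask as a dying catalyst. The thing to watch is the plateau's quotient.

**The forecast.** It read the stop otherwise, “This looks like the catalyst dying”, and gave 70% at 15 h, oak as best, 70% after cedar and 70.3% after ash.

**The result.** The flask stood at 70.6% at 15 h. Elm added 17 points, ash 7 points, cedar 0 points and oak 0 points, so the best was elm; target reached 70.6% after cedar and 77.6% after ash.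

    starting material + free enzyme ⇌ first complex (K = 79.0 M⁻¹, k = 73400 M⁻¹ s⁻¹)
    first complex ⇌ loaded enzyme + first product (K = 0.0193 M, k = 4790 min⁻¹)
    second substrate + loaded enzyme ⇌ second complex (K = 13.0 M⁻¹, k = 48800 M⁻¹ min⁻¹)
    second complex ⇌ free enzyme + target (K = 0.0260 M, k = 1700 min⁻¹)
    precatalyst → free enzyme (k = 0.00511 min⁻¹)

**Equal charges.** We parted on oak: in the flask at 15.0 h free enzyme made up 44.2% of the catalyst charged, and oak added 0 points. My quotient's 77.2% for ash stands beside the flask's 77.6%. In the neighbouring flask, with 1.00 equiv of second substrate and other charges held, equal charges make the quotient a square, so its root is target over starting material, and I reckon target at 41.4%. That neighbouring flask held 41.8% target and 58.2% starting material at 15 h.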